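Flavone numbering is used (ring A benzo, ring C pyranone, ring B anisyl). Ring C is cut at C3–C4 and O1–C8a. Ring A is symmetric about its C4a–C7 axis: C5 and C8a are the two neighbours of C4a, which holds the C4 ketone, and both are meta to the prenyl ether on C7, so a 4-prenyloxybenzoate fluorinated on both carbons next to the ester (3) offers two identical leaving groups. In one flask the lithium enolate of a MOM-protected ring B ketol (5) is acylated at carbon by this ester and the diketonate oxygen displaces one fluoride, completing the pyranone; the other fluoride later becomes the C5 hydroxyl.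

Key step: step 3

Assumption: the target has no stereocentre and the prenyl alkene carries two identical methyl groups, so no configuration has to be set; compounds 1, 2 and 4 are taken as catalogue chemicals.

Step 1
Reactants: 1 methyl 2,6-difluoro-4-hydroxybenzoate; 2 prenyl bromide (1-bromo-3-methylbut-2-ene)
Product: 3 methyl 2,6-difluoro-4-[(3-methylbut-2-en-1-yl)oxy]benzoate
Conditions: K2CO3, DMF, rt
Reagents that add atoms: none
Why: Williamson ether synthesis, in which the phenol, made acidic by the para ester and the two meta fluorines, is ionised by carbonate and alkylated at oxygen by the reactive allylic bromide in an SN2 reaction, while the electron-rich phenoxide ring keeps its ester and fluorides untouched.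

Step 2
Reactants: 4 2-hydroxy-1-(4-methoxyphenyl)ethan-1-one
Product: 5 2-(methoxymethoxy)-1-(4-methoxyphenyl)ethan-1-one
Conditions: MOMCl, i-Pr2NEt, CH2Cl2, 0 °C to rt
Reagents that add atoms: chloromethyl methyl ether (MOMCl), COCCl
Why: Methoxymethylation of a primary alcohol (O-alkylation by the α-chloro ether with the hindered amine as acid scavenger) should give a formaldehyde acetal that is inert to amide and hydride bases and that caps the future O3 so that it cannot take part in the later ring closure.

Step 3
Reactants: 5 2-(methoxymethoxy)-1-(4-methoxyphenyl)ethan-1-one; 3 methyl 2,6-difluoro-4-[(3-methylbut-2-en-1-yl)oxy]benzoate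
Product: 7 5-fluoro-3-(methoxymethoxy)-2-(4-methoxyphenyl)-7-[(3-methylbut-2-en-1-yl)oxy]-4H-chromen-4-one, via lithium diketonate 6 (not isolated)
Conditions: LiN(SiMe3)2 (1.05 equiv), THF, −78 °C to rt; then DMF, 70 °C
Reagents that add atoms: none
Why: LiN(SiMe3)2 turns ketone 5 into its lithium enolate, chelated through the α-acetal oxygen, whose carbon adds to the carbonyl of the non-enolisable ester 3 and expels methoxide (Claisen condensation, bond C3–C4); the methoxide at once deprotonates the more acidic diketone to 6, so one equivalent of amide should suffice and no alkoxide is left in the flask. After dilution with DMF and warming, the anisoyl oxygen of the delocalised diketonate 6 adds to C8a, ortho to the new C4 ketone, and fluoride leaves from the Meisenheimer adduct (SNAr, bond O1–C8a). The closest known reaction type is the one-pot acylation and fluoride displacement of ortho-fluorobenzoyl donors with ketone enolates that leads to flavones. Ring C closes as a six-membered ring by addition–elimination at an aromatic carbon; attack through C3 or through the C4 oxygen would need a four-membered ring, and O3 is blocked as its acetal. No stereocentre is formed. The step needs acylation at carbon and not at oxygen, which is expected because an enol ester would revert under the alkoxide present whereas the C-acylated product is drained off as its diketonate, and it needs loss of one fluoride only, which follows because the two fluorides are equivalent before closure and the one left at C5 then meets neither a tethered nucleophile nor free alkoxide.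

Step 4
Reactants: 7 5-fluoro-3-(methoxymethoxy)-2-(4-methoxyphenyl)-7-[(3-methylbut-2-en-1-yl)oxy]-4H-chromen-4-one
Product: 9 5-hydroxy-3-(methoxymethoxy)-2-(4-methoxyphenyl)-7-[(3-methylbut-2-en-1-yl)oxy]-4H-chromen-4-one, via sulfonylethyl ether 8 (not isolated)
Conditions: MeSO2CH2CH2OH (1.5 equiv), NaH (3 equiv), DMF, 0 °C to rt; aq. NH4Cl
Reagents that add atoms: 2-(methylsulfonyl)ethanol, CS(=O)(=O)CCO
Why: Nucleophilic aromatic substitution followed by E1cB elimination (the hydroxide-surrogate method for activated aryl fluorides), in which the sodium alkoxide adds at C5, ortho to the C4 carbonyl and with both ring oxygens (O1 on C8a, the ether on C7) only in meta positions, fluoride leaves, and excess hydride removes the proton next to the sulfone in ether 8 so that methyl vinyl sulfone is expelled and the C5 phenoxide is released, while acetal, prenyl ether and methyl ether are stable to base.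

Step 5
Reactants: 9 5-hydroxy-3-(methoxymethoxy)-2-(4-methoxyphenyl)-7-[(3-methylbut-2-en-1-yl)oxy]-4H-chromen-4-one
Product: 10 3,5-dihydroxy-2-(4-methoxyphenyl)-7-[(3-methylbut-2-en-1-yl)oxy]-4H-chromen-4-one
Conditions: 1 M HCl, MeOH–THF, rt
Reagents that add atoms: none
Why: Acid-catalysed transacetalisation (cleavage of a methoxymethyl ether), in which the formaldehyde acetal on O3 ionises to an oxocarbenium ion that is passed on to methanol under dilute acid at room temperature, conditions under which the allylic aryl ether on C7, which needs stronger acid to ionise to the prenyl cation, and the methyl ether should stay intact.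

Compound list
1 | methyl 2,6-difluoro-4-hydroxybenzoate | COC(=O)c1c(F)cc(O)cc1F | starting material
2 | prenyl bromide (1-bromo-3-methylbut-2-ene) | CC(C)=CCBr | starting material
3 | methyl 2,6-difluoro-4-[(3-methylbut-2-en-1-yl)oxy]benzoate | COC(=O)c1c(F)cc(OCC=C(C)C)cc1F | intermediate
4 | 2-hydroxy-1-(4-methoxyphenyl)ethan-1-one | COc1ccc(C(=O)CO)cc1 | starting material
5 | 2-(methoxymethoxy)-1-(4-methoxyphenyl)ethan-1-one | COCOCC(=O)c1ccc(OC)cc1 | intermediate
6 | 1-{2,6-difluoro-4-[(3-methylbut-2-en-1-yl)oxy]phenyl}-2-(methoxymethoxy)-3-(4-methoxyphenyl)propane-1,3-dione, formed as its lithium enolate and drawn as the neutral diketone (C2 is planar in the enolate, no defined configuration) | COCOC(C(=O)c1ccc(OC)cc1)C(=O)c1c(F)cc(OCC=C(C)C)cc1F | intermediate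
7 | 5-fluoro-3-(methoxymethoxy)-2-(4-methoxyphenyl)-7-[(3-methylbut-2-en-1-yl)oxy]-4H-chromen-4-one | COCOc1c(-c2ccc(OC)cc2)oc2cc(OCC=C(C)C)cc(F)c2c1=O | intermediate
8 | 3-(methoxymethoxy)-2-(4-methoxyphenyl)-7-[(3-methylbut-2-en-1-yl)oxy]-5-[2-(methylsulfonyl)ethoxy]-4H-chromen-4-one | COCOc1c(-c2ccc(OC)cc2)oc2cc(OCC=C(C)C)cc(OCCS(C)(=O)=O)c2c1=O | intermediate
9 | 5-hydroxy-3-(methoxymethoxy)-2-(4-methoxyphenyl)-7-[(3-methylbut-2-en-1-yl)oxy]-4H-chromen-4-one | COCOc1c(-c2ccc(OC)cc2)oc2cc(OCC=C(C)C)cc(O)c2c1=O | intermediate
10 | 3,5-dihydroxy-2-(4-methoxyphenyl)-7-[(3-methylbut-2-en-1-yl)oxy]-4H-chromen-4-one | COc1ccc(-c2oc3cc(OCC=C(C)C)cc(O)c3c(=O)c2O)cc1 | target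

Total step count: 5
Longest linear sequence: 4 steps (step 1 or step 2, then steps 3, 4 and 5)

Steps most likely to fail

Step 3. What may go wrong: the condensation may stall with only one equivalent of base, and with more base the liberated methoxide may attack a ring fluoride. The lithium chelate of the diketonate may also close slowly. Fallback: setting out from 3, the ester is saponified (LiOH, THF–H2O, rt) to 2,6-difluoro-4-[(3-methylbut-2-en-1-yl)oxy]benzoic acid F1, which 1,1'-carbonyldiimidazole in THF converts into the acyl imidazole {2,6-difluoro-4-[(3-methylbut-2-en-1-yl)oxy]phenyl}(1H-imidazol-1-yl)methanone F2. F2 is added at −78 °C to the enolate of 5 made with two equivalents of LiN(SiMe3)2. Work-up with aqueous NH4Cl should give the diketone 6, now isolated, and K2CO3 in DMF at 60 °C closes ring C, so that the fallback comes back at 7. The leaving group is then imidazolide, and the neutral fluorochromone never meets an alkoxide.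

Step 5. What may go wrong: acid-induced ionisation of the prenyl ether, with loss of the prenyl group or its migration to C6 or C8, before or alongside cleavage of the acetal. Fallback: setting out from 9, both acid-labile groups are removed on purpose (3 M HCl in MeOH, reflux, with methanol as trap for the prenyl cation) to give 3,5,7-trihydroxy-2-(4-methoxyphenyl)-4H-chromen-4-one F3. One equivalent of prenyl bromide 2 with one equivalent of K2CO3 in acetone should then alkylate the most acidic hydroxyl, the one on C7, which is para to the carbonyl. The hydroxyls on C5 and C3 are hydrogen-bonded to the C4 carbonyl and less acidic. The fallback comes back at the target 10.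

Step 4. What may go wrong: slow substitution at C5, because the pyranone carbonyl is only a vinylogous ester. Reversible addition of the alkoxide at C2, or re-addition of the phenoxide to methyl vinyl sulfone, may compete. Fallback: setting out from 7, the fluoride is displaced by sodium 2-(trimethylsilyl)ethoxide (2-(trimethylsilyl)ethanol, NaH, DMF, rt to 50 °C) to give the isolated ether 3-(methoxymethoxy)-2-(4-methoxyphenyl)-7-[(3-methylbut-2-en-1-yl)oxy]-5-[2-(trimethylsilyl)ethoxy]-4H-chromen-4-one F4. Fluoride (Bu4NF, THF, 50 °C) then fragments the silylethyl group and frees the C5 hydroxyl, so that the fallback comes back at 9. Unmasking is thus separated from substitution, and no Michael acceptor is formed.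

Further compounds
F1 | step 3 | 2,6-difluoro-4-[(3-methylbut-2-en-1-yl)oxy]benzoic acid | O=C(O)c1c(F)cc(OCC=C(C)C)cc1F
F2 | step 3 | {2,6-difluoro-4-[(3-methylbut-2-en-1-yl)oxy]phenyl}(1H-imidazol-1-yl)methanone | O=C(c1c(F)cc(OCC=C(C)C)cc1F)n1ccnc1
F3 | step 5 | 3,5,7-trihydroxy-2-(4-methoxyphenyl)-4H-chromen-4-one | COc1ccc(-c2oc3cc(O)cc(O)c3c(=O)c2O)cc1
F4 | step 4 | 3-(methoxymethoxy)-2-(4-methoxyphenyl)-7-[(3-methylbut-2-en-1-yl)oxy]-5-[2-(trimethylsilyl)ethoxy]-4H-chromen-4-one | COCOc1c(-c2ccc(OC)cc2)oc2cc(OCC=C(C)C)cc(OCC[Si](C)(C)C)c2c1=O
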